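The plan rests on cutting the C6–O bond of the 1,2-dioxane ring. C6 is a fully substituted carbon bearing oxygen, a methyl group, ring carbon C5 and chain carbon C7. This is the pattern of a 2-methylglycidol-type epoxide, so the ring is closed by letting a C3 hydroperoxide open a C6–C7 epoxide at its tertiary carbon. This single step forms the C6–O bond, builds the peroxide ring, sets C6 by inversion and releases C7 as a primary alcohol for chain growth. The precursor is an acyclic 3S hydroperoxide that carries a vinyl group as latent C1 ester and a 6R 2,2-disubstituted epoxide. The C11–C18 carbinol arrives late by Negishi coupling.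

Key step: step 8

Remark: atom labels follow the target chain (C1 ester carbon, C3–C6 dioxane carbons, C10 and C14 methylene-bearing carbons, C13 carbinol, C18 gem-dimethyl carbon). The target is 2R,3S,6R,13R. The descriptors of C2 and C6 change along the route where substituent priorities change. C6 comes from 1 by retention (steps 1, 2) and one inversion (step 8). C3 comes from the anti crotylation product by one inversion (step 6).

Step 1
Reactants: 1 (S)-2-methylglycidol; 2 allylmagnesium bromide
Product: 3 (2R)-2-methylhex-5-ene-1,2-diol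
Conditions: 2 (2.5 equiv), CuI (10 mol %), THF, −40 to 0 °C; aqueous quench
Reagents that add atoms: none
Why: Copper-catalysed Grignard opening of a terminal epoxide (SN2 at the unsubstituted ring CH2, future C5) leaves the oxygen-bearing stereocentre (future C6) untouched, the first equivalent of 2 only deprotonates the alcohol, and a Payne shift of the alkoxide would be degenerate and return the same enantiomer.

Step 2
Reactants: 3 (2R)-2-methylhex-5-ene-1,2-diol
Product: 5 (2R)-2-(but-3-en-1-yl)-2-methyloxirane, via primary monotosylate 4 (not isolated)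
Conditions: NaH (2.2 equiv), THF, 0 °C; 1-(p-toluenesulfonyl)imidazole, 0 °C to rt
Reagents that add atoms: none
Why: One-pot selective sulfonylation and Williamson-type 3-exo-tet closure, in which the primary alkoxide is tosylated and the tertiary alkoxide displaces the tosylate at C7, so the C6–O bond is never broken, its configuration is retained and the epoxide now spans C6–C7.

Step 3
Reactants: 5 (2R)-2-(but-3-en-1-yl)-2-methyloxirane
Product: 6 3-[(2R)-2-methyloxiran-2-yl]propanal
Conditions: O3, CH2Cl2, −78 °C; PPh3, −78 °C to rt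
Reagents that add atoms: ozone [O-][O+]=O
Why: Ozonolysis with reductive work-up cleaves the only alkene to the C3 aldehyde, and the epoxide is inert to ozone and to PPh3 under these conditions.

Step 4
Reactants: 6 3-[(2R)-2-methyloxiran-2-yl]propanal; 7 (E)-but-2-ene
Product: 10 (3S,4R)-3-methyl-6-[(2R)-2-methyloxiran-2-yl]hex-1-en-4-ol, via (E)-crotylpotassium 8 (not isolated), via (E)-crotylborane 9 (not isolated)
Conditions: 7, n-BuLi, KOtBu, THF, −78 to −45 °C; (−)-Ipc2BOMe [from (+)-α-pinene], −78 °C; BF3·OEt2; 6, −78 °C; NaBO3·4H2O, THF/H2O, rt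
Reagents that add atoms: none
Why: Brown asymmetric crotylboration, in which the closed chair transition state turns the E geometry of 9 into the anti C2/C3 relation, the isopinocampheyl groups derived from (+)-α-pinene steer the crotyl group to the Si face of 6 and so set C2 as S and C3 as R, the remote C6 centre has no say, and BF3 is consumed by the alkoxides present so that the epoxide meets no free Lewis acid.

Step 5
Reactants: 11 2,3-dimethylbut-2-ene
Product: 12 2-hydroperoxy-2-methoxypropane
Conditions: O3, MeOH/CH2Cl2, −78 °C; kept and used as a solution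
Reagents that add atoms: ozone [O-][O+]=O; methanol CO
Why: Ozonolysis in a participating solvent, in which the Criegee carbonyl oxide released from the tetrasubstituted alkene is trapped by methanol as the α-methoxy hydroperoxide, an acid-labile carrier of the OOH group.

Step 6
Reactants: 10 (3S,4R)-3-methyl-6-[(2R)-2-methyloxiran-2-yl]hex-1-en-4-ol; 12 2-hydroperoxy-2-methoxypropane
Product: 14 (2R)-2-{(3S,4S)-3-[(2-methoxypropan-2-yl)peroxy]-4-methylhex-5-en-1-yl}-2-methyloxirane, via C3 triflate 13 (not isolated)
Conditions: Tf2O, 2,6-lutidine, CH2Cl2, −78 °C; then precooled 12 (4 equiv) and KOtBu (3.5 equiv) in THF, −78 to −20 °C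
Reagents that add atoms: none
Why: Sulfonate activation followed by SN2 alkylation of a peroxide anion, an α-effect nucleophile of low basicity, so that backside substitution in the cold should outrun E2 loss of the allylic C2–H and inverts C3 from R to S while the base-stable epoxide and the vinyl group are spectators.

Step 7
Reactants: 14 (2R)-2-{(3S,4S)-3-[(2-methoxypropan-2-yl)peroxy]-4-methylhex-5-en-1-yl}-2-methyloxirane
Product: 15 (2R)-2-[(3S,4S)-3-hydroperoxy-4-methylhex-5-en-1-yl]-2-methyloxirane
Conditions: pyridinium p-toluenesulfonate (10 mol %), MeOH, 0 °C; NaHCO3 quench; used at once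
Reagents that add atoms: none
Why: Acid-catalysed transketalisation, in which the peroxyketal ionises to a stabilised oxocarbenium ion under a buffered acid too weak to open the epoxide at 0 °C, methanol carries the acetone unit away, no stereocentre is touched, and any premature ring closure only anticipates step 8.

Step 8
Reactants: 15 (2R)-2-[(3S,4S)-3-hydroperoxy-4-methylhex-5-en-1-yl]-2-methyloxirane
Product: 16 [(3S,6S)-6-[(2S)-but-3-en-2-yl]-3-methyl-1,2-dioxan-3-yl]methanol
Conditions: (+)-camphor-10-sulfonic acid (10 mol %), CH2Cl2 (0.02 M), 0 °C to rt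
Reagents that add atoms: none
Why: This is an acid-catalysed intramolecular epoxide opening by a hydroperoxide, the peroxide counterpart of the familiar acid-promoted cyclisation of epoxy alcohols and itself an established entry to 1,2-dioxanes. The sulfonic acid activates the epoxide oxygen, the C6–O bond lengthens because C6 is the carbon that best carries positive charge, and the terminal oxygen of the C3 hydroperoxide adds to C6 from the face opposite the departing oxygen before a free cation can form. The 1,2-dioxane ring (O, O, C3, C4, C5, C6) closes in the 6-exo-tet mode, with the breaking C6–O bond outside the new ring and ending as the C7 primary alcohol. C6 is the only new stereocentre and is fixed by inversion of the 6R epoxide carbon inherited from 1, C2 and C3 are spectators, and the chair-like transition state holds the C3 side chain and C7 equatorial and only the methyl group axial, so no strain opposes the stereospecific path. The step needs attack at C6 instead of C7 (7-endo) and substitution instead of ionisation or 1,2-hydride shift, and ring size and Markovnikov polarisation both point to C6 while a non-nucleophilic solvent, dilution, low temperature and a catalytic acid keep the opening concerted. The vinyl group, the secondary C3–O bond and the O–O bond are inert under these conditions.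

Step 9
Reactants: 16 [(3S,6S)-6-[(2S)-but-3-en-2-yl]-3-methyl-1,2-dioxan-3-yl]methanol
Product: 18 (2R)-2-[(3S,6S)-6-(hydroxymethyl)-6-methyl-1,2-dioxan-3-yl]propanoic acid, via C1 aldehyde 17 (not isolated)
Conditions: O3, CH2Cl2, −78 °C; Me2S, −78 °C to rt; concentrate; NaClO2, NaH2PO4, 2-methylbut-2-ene, t-BuOH/H2O, 0 °C to rt
Reagents that add atoms: ozone [O-][O+]=O; sodium chlorite [Na+].[O-]Cl=O
Why: Ozonolysis with a sulfide work-up mild enough to spare the dialkyl peroxide, followed by Pinnick oxidation of the crude aldehyde, turns the vinyl group into the C1 acid under neutral to weakly acidic conditions, so C2 is not epimerised and the primary alcohol is untouched.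

Step 10
Reactants: 18 (2R)-2-[(3S,6S)-6-(hydroxymethyl)-6-methyl-1,2-dioxan-3-yl]propanoic acid
Product: 19 methyl (2R)-2-[(3S,6S)-6-(hydroxymethyl)-6-methyl-1,2-dioxan-3-yl]propanoate
Conditions: TMSCHN2, toluene/MeOH, 0 °C
Reagents that add atoms: (trimethylsilyl)diazomethane C[Si](C)(C)C=[N+]=[N-]
Why: O-Methylation of the carboxylic acid with a diazoalkane needs neither base nor strong acid, so β-elimination of the C3 peroxide and epimerisation at C2 cannot start and the alcohol is not alkylated.

Step 11
Reactants: 19 methyl (2R)-2-[(3S,6S)-6-(hydroxymethyl)-6-methyl-1,2-dioxan-3-yl]propanoate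
Product: 20 methyl (2R)-2-[(3S,6S)-6-formyl-6-methyl-1,2-dioxan-3-yl]propanoate
Conditions: Dess–Martin periodinane, CH2Cl2, 0 °C to rt
Reagents that add atoms: none
Why: Dess–Martin oxidation converts the neopentyl-type primary alcohol into the aldehyde under near-neutral conditions, and because C6 bears no hydrogen the α-peroxy aldehyde can neither enolise nor eliminate.

Step 12
Reactants: 21 3-bromobut-3-en-1-ol
Product: 22 2-bromo-4-iodobut-1-ene
Conditions: I2, PPh3, imidazole, CH2Cl2, 0 °C
Reagents that add atoms: iodine II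
Why: Appel-type iodination (alkoxyphosphonium formation, then SN2 by iodide) of an unhindered primary alcohol, to which the vinyl bromide is inert.

Step 13
Reactants: 22 2-bromo-4-iodobut-1-ene
Product: 23 (3-bromobut-3-en-1-yl)triphenylphosphonium iodide
Conditions: PPh3, MeCN, reflux
Reagents that add atoms: triphenylphosphine c1ccc(cc1)P(c1ccccc1)c1ccccc1
Why: Quaternisation of the phosphine by the primary iodide (SN2), the sp2 C–Br bond being unreactive toward PPh3.

Step 14
Reactants: 20 methyl (2R)-2-[(3S,6S)-6-formyl-6-methyl-1,2-dioxan-3-yl]propanoate; 23 (3-bromobut-3-en-1-yl)triphenylphosphonium iodide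
Product: 25 methyl (2R)-2-{(3S,6S)-6-[(1Z)-4-bromopenta-1,4-dien-1-yl]-6-methyl-1,2-dioxan-3-yl}propanoate, via phosphorus ylide 24 (not isolated)
Conditions: 23, NaHMDS (1.0 equiv), THF, −78 °C; then 20, −78 to 0 °C
Reagents that add atoms: none
Why: Wittig olefination with a non-stabilised ylide, preformed with exactly one equivalent of base so that the ester and its β-peroxide meet no free amide, adds C8–C10 and the methylene carbon to the non-enolisable aldehyde, and the expected Z geometry is irrelevant because the alkene is reduced next.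

Step 15
Reactants: 25 methyl (2R)-2-{(3S,6S)-6-[(1Z)-4-bromopenta-1,4-dien-1-yl]-6-methyl-1,2-dioxan-3-yl}propanoate
Product: 26 methyl (2R)-2-[(3S,6R)-6-(4-bromopent-4-en-1-yl)-6-methyl-1,2-dioxan-3-yl]propanoate
Conditions: KO2CN=NCO2K, AcOH, MeOH, 0 °C to rt, added in portions and stopped at full conversion of 25
Reagents that add atoms: none
Why: Diimide reduction (concerted syn transfer of H2) is the standard way to saturate an alkene without cleaving an O–O bond, and it should prefer the strained cis-dialkyl alkene C7=C8 over the bromoalkene because halogen-bearing alkenes are poor diimide acceptors, as the usual stop of haloalkyne reductions at the haloalkene shows.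

Step 16
Reactants: 27 2,2-dimethylcyclohexanone
Product: 28 2-bromo-3,3-dimethylcyclohex-1-ene-1-carbaldehyde
Conditions: PBr3, DMF, CHCl3, 0 °C to reflux; ice-water
Reagents that add atoms: N,N-dimethylformamide CN(C)C=O; phosphorus tribromide BrP(Br)Br; water O
Why: Vilsmeier–Haack–Arnold bromoformylation, in which 27 can enolise only toward C14, so formylation occurs there and the activated carbonyl carbon C13 takes up bromide to give one regioisomer of the β-bromo enal.

Step 17
Reactants: 28 2-bromo-3,3-dimethylcyclohex-1-ene-1-carbaldehyde; 29 allyltributylstannane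
Product: 30 3,3-dimethyl-2-(prop-2-en-1-yl)cyclohex-1-ene-1-carbaldehyde
Conditions: Pd2(dba)3 (2.5 mol %), AsPh3 (10 mol %), NMP, 60 °C
Reagents that add atoms: none
Why: Stille coupling of an electron-poor alkenyl bromide, with a weakly donating ligand that speeds transmetalation at the hindered C13 and with no base present that could move the skipped diene into conjugation.

Step 18
Reactants: 30 3,3-dimethyl-2-(prop-2-en-1-yl)cyclohex-1-ene-1-carbaldehyde
Product: 31 [3,3-dimethyl-2-(prop-2-en-1-yl)cyclohex-1-en-1-yl]methanol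
Conditions: NaBH4, CeCl3·7H2O, MeOH, 0 °C
Reagents that add atoms: none
Why: Luche reduction gives clean 1,2-reduction of the enal to the allylic alcohol needed for directed epoxidation.

Step 19
Reactants: 31 [3,3-dimethyl-2-(prop-2-en-1-yl)cyclohex-1-en-1-yl]methanol
Product: 32 [(1R,6R)-5,5-dimethyl-6-(prop-2-en-1-yl)-7-oxabicyclo[4.1.0]heptan-1-yl]methanol
Conditions: Ti(OiPr)4 (20 mol %), D-(−)-diethyl tartrate (24 mol %), t-BuOOH, 4 Å sieves, CH2Cl2, −20 °C
Reagents that add atoms: tert-butyl hydroperoxide CC(C)(C)OO
Why: Sharpless asymmetric epoxidation, in which the titanium tartrate binds the allylic alkoxide and the hydroperoxide and delivers oxygen to one face of C13=C14, D-(−)-tartrate making the hydroxymethyl-bearing carbon C14 R and, by syn addition, C13 R, while the allyl alkene lacks a directing hydroxyl group and stays intact.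

Step 20
Reactants: 32 [(1R,6R)-5,5-dimethyl-6-(prop-2-en-1-yl)-7-oxabicyclo[4.1.0]heptan-1-yl]methanol
Product: 33 (1R,6S)-6-(iodomethyl)-2,2-dimethyl-1-(prop-2-en-1-yl)-7-oxabicyclo[4.1.0]heptane
Conditions: I2, PPh3, imidazole, THF, 0 °C to rt
Reagents that add atoms: iodine II
Why: Appel-type iodination, eased because the carbinol carbon sits on an epoxide carbon whose tied-back bonds open the SN2 trajectory, under buffered conditions that epoxides tolerate.

Step 21
Reactants: 33 (1R,6S)-6-(iodomethyl)-2,2-dimethyl-1-(prop-2-en-1-yl)-7-oxabicyclo[4.1.0]heptane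
Product: 34 2-[(1R,6S)-6-(iodomethyl)-2,2-dimethyl-7-oxabicyclo[4.1.0]heptan-1-yl]ethan-1-ol
Conditions: O3 (to the first blue tint), CH2Cl2/MeOH, −78 °C; NaBH4, −78 to 0 °C
Reagents that add atoms: ozone [O-][O+]=O
Why: Ozonolysis with borohydride work-up shortens the allyl group to the two-carbon C12–C11 alcohol, since the terminal alkene reacts far faster with ozone than a primary alkyl iodide and borohydride touches neither the epoxide nor the hindered iodide at 0 °C.

Step 22
Reactants: 34 2-[(1R,6S)-6-(iodomethyl)-2,2-dimethyl-7-oxabicyclo[4.1.0]heptan-1-yl]ethan-1-ol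
Product: 35 (1R)-1-(2-hydroxyethyl)-2,2-dimethyl-6-methylidenecyclohexan-1-ol
Conditions: Zn dust, EtOH, reflux
Reagents that add atoms: none
Why: Zinc-mediated reductive β-elimination of a 2,3-epoxy iodide, the standard transposition of Sharpless epoxy alcohols, breaks only the C14–O bond, creates C14=CH2 regiospecifically and leaves the C13–O bond and its R configuration intact.

Step 23
Reactants: 35 (1R)-1-(2-hydroxyethyl)-2,2-dimethyl-6-methylidenecyclohexan-1-ol
Product: 36 (1R)-1-(2-iodoethyl)-2,2-dimethyl-6-methylidenecyclohexan-1-ol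
Conditions: I2 (1.05 equiv), PPh3, imidazole, CH2Cl2, 0 °C
Reagents that add atoms: iodine II
Why: Appel-type iodination is selective for the primary alcohol because the crowded tertiary allylic alcohol does not form the alkoxyphosphonium salt.

Step 24
Reactants: 36 (1R)-1-(2-iodoethyl)-2,2-dimethyl-6-methylidenecyclohexan-1-ol
Product: 37 triethyl{[(1R)-1-(2-iodoethyl)-2,2-dimethyl-6-methylidenecyclohexyl]oxy}silane
Conditions: Et3SiOTf, 2,6-lutidine, CH2Cl2, −78 to 0 °C
Reagents that add atoms: triethylsilyl trifluoromethanesulfonate CC[Si](CC)(CC)OS(=O)(=O)C(F)(F)F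
Why: Silylation with a silyl triflate and a hindered pyridine base is the method of choice for crowded tertiary alcohols and removes the only acidic proton before the organozinc reagent is made.

Step 25
Reactants: 37 triethyl{[(1R)-1-(2-iodoethyl)-2,2-dimethyl-6-methylidenecyclohexyl]oxy}silane; 26 methyl (2R)-2-[(3S,6R)-6-(4-bromopent-4-en-1-yl)-6-methyl-1,2-dioxan-3-yl]propanoate
Product: 39 13-O-triethylsilyl ether of the target, via alkylzinc iodide 38 (not isolated)
Conditions: 37, Zn dust (activated with cat. BrCH2CH2Br and Me3SiCl), LiCl, THF, 40 °C; decant from Zn; 26, Pd(dppf)Cl2 (5 mol %), THF, rt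
Reagents that add atoms: none
Why: Negishi sp3–sp2 coupling, in which zinc inserts into the primary C–I bond, the alkylzinc iodide tolerates ester, silyl ether and alkenes and is too weak a nucleophile to attack the O–O bond, the dppf ligand suppresses β-hydride elimination, no base is present that could trigger retro-oxa-Michael opening of the β-peroxy ester, and saturated 1,2-dioxanes are known to survive cross-coupling with zerovalent palladium.

Step 26
Reactants: 39 13-O-triethylsilyl ether of the target
Product: 40 methyl (2R)-2-[(3S,6R)-6-(4-{2-[(1R)-1-hydroxy-2,2-dimethyl-6-methylidenecyclohexyl]ethyl}pent-4-en-1-yl)-6-methyl-1,2-dioxan-3-yl]propanoate (target)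
Conditions: HF·pyridine, pyridine, THF, 0 °C to rt
Reagents that add atoms: none
Why: Fluoride-mediated desilylation in a pyridine-buffered medium is neither basic enough to open the β-peroxy ester nor acidic enough to ionise the tertiary allylic alcohol, and it touches no stereocentre.

Compound list
1 | (S)-2-methylglycidol | C[C@]1(CO)CO1 | starting material
2 | allylmagnesium bromide | C=CC[Mg]Br | starting material
3 | (2R)-2-methylhex-5-ene-1,2-diol | C[C@](O)(CO)CCC=C | intermediate
4 | (2R)-2-hydroxy-2-methylhex-5-en-1-yl 4-methylbenzenesulfonate | C[C@](O)(COS(=O)(=O)c1ccc(C)cc1)CCC=C | intermediate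
5 | (2R)-2-(but-3-en-1-yl)-2-methyloxirane | C[C@]1(CO1)CCC=C | intermediate
6 | 3-[(2R)-2-methyloxiran-2-yl]propanal | C[C@]1(CO1)CCC=O | intermediate
7 | (E)-but-2-ene | C/C=C/C | starting material
8 | (E)-crotylpotassium | C/C=C/C[K] | intermediate
9 | (E)-crotylbis(isopinocampheyl)borane, Ipc from (+)-α-pinene | C/C=C/CB([C@@H]1C[C@@H]2C[C@H]([C@H]1C)C2(C)C)[C@@H]1C[C@@H]2C[C@H]([C@H]1C)C2(C)C | intermediate
10 | (3S,4R)-3-methyl-6-[(2R)-2-methyloxiran-2-yl]hex-1-en-4-ol | C[C@]1(CO1)CC[C@@H](O)[C@@H](C)C=C | intermediate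
11 | 2,3-dimethylbut-2-ene | CC(C)=C(C)C | starting material
12 | 2-hydroperoxy-2-methoxypropane | COC(C)(C)OO | intermediate
13 | (3S,4R)-3-methyl-6-[(2R)-2-methyloxiran-2-yl]hex-1-en-4-yl trifluoromethanesulfonate | C[C@]1(CO1)CC[C@@H](OS(=O)(=O)C(F)(F)F)[C@@H](C)C=C | intermediate
14 | (2R)-2-{(3S,4S)-3-[(2-methoxypropan-2-yl)peroxy]-4-methylhex-5-en-1-yl}-2-methyloxirane | C[C@]1(CO1)CC[C@H](OOC(C)(C)OC)[C@@H](C)C=C | intermediate
15 | (2R)-2-[(3S,4S)-3-hydroperoxy-4-methylhex-5-en-1-yl]-2-methyloxirane | C[C@]1(CO1)CC[C@H](OO)[C@@H](C)C=C | intermediate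
16 | [(3S,6S)-6-[(2S)-but-3-en-2-yl]-3-methyl-1,2-dioxan-3-yl]methanol | OC[C@]1(C)CC[C@@H]([C@@H](C)C=C)OO1 | intermediate
17 | (2R)-2-[(3S,6S)-6-(hydroxymethyl)-6-methyl-1,2-dioxan-3-yl]propanal | OC[C@]1(C)CC[C@@H]([C@@H](C)C=O)OO1 | intermediate
18 | (2R)-2-[(3S,6S)-6-(hydroxymethyl)-6-methyl-1,2-dioxan-3-yl]propanoic acid | OC[C@]1(C)CC[C@@H]([C@@H](C)C(=O)O)OO1 | intermediate
19 | methyl (2R)-2-[(3S,6S)-6-(hydroxymethyl)-6-methyl-1,2-dioxan-3-yl]propanoate | OC[C@]1(C)CC[C@@H]([C@@H](C)C(=O)OC)OO1 | intermediate
20 | methyl (2R)-2-[(3S,6S)-6-formyl-6-methyl-1,2-dioxan-3-yl]propanoate | O=C[C@]1(C)CC[C@@H]([C@@H](C)C(=O)OC)OO1 | intermediate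
21 | 3-bromobut-3-en-1-ol | C=C(Br)CCO | starting material
22 | 2-bromo-4-iodobut-1-ene | C=C(Br)CCI | intermediate
23 | (3-bromobut-3-en-1-yl)triphenylphosphonium iodide | C=C(Br)CC[P+](c1ccccc1)(c1ccccc1)c1ccccc1.[I-] | intermediate
24 | (3-bromobut-3-en-1-ylidene)triphenylphosphorane | C=C(Br)CC=P(c1ccccc1)(c1ccccc1)c1ccccc1 | intermediate
25 | methyl (2R)-2-{(3S,6S)-6-[(1Z)-4-bromopenta-1,4-dien-1-yl]-6-methyl-1,2-dioxan-3-yl}propanoate | C=C(Br)C/C=C\[C@]1(C)CC[C@@H]([C@@H](C)C(=O)OC)OO1 | intermediate
26 | methyl (2R)-2-[(3S,6R)-6-(4-bromopent-4-en-1-yl)-6-methyl-1,2-dioxan-3-yl]propanoate | C=C(Br)CCC[C@]1(C)CC[C@@H]([C@@H](C)C(=O)OC)OO1 | intermediate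
27 | 2,2-dimethylcyclohexanone | CC1(C)CCCCC1=O | starting material
28 | 2-bromo-3,3-dimethylcyclohex-1-ene-1-carbaldehyde | O=CC1=C(Br)C(C)(C)CCC1 | intermediate
29 | allyltributylstannane | C=CC[Sn](CCCC)(CCCC)CCCC | starting material
30 | 3,3-dimethyl-2-(prop-2-en-1-yl)cyclohex-1-ene-1-carbaldehyde | O=CC1=C(CC=C)C(C)(C)CCC1 | intermediate
31 | [3,3-dimethyl-2-(prop-2-en-1-yl)cyclohex-1-en-1-yl]methanol | OCC1=C(CC=C)C(C)(C)CCC1 | intermediate
32 | [(1R,6R)-5,5-dimethyl-6-(prop-2-en-1-yl)-7-oxabicyclo[4.1.0]heptan-1-yl]methanol | OC[C@]12CCCC(C)(C)[C@@]1(CC=C)O2 | intermediate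
33 | (1R,6S)-6-(iodomethyl)-2,2-dimethyl-1-(prop-2-en-1-yl)-7-oxabicyclo[4.1.0]heptane | IC[C@]12CCCC(C)(C)[C@@]1(CC=C)O2 | intermediate
34 | 2-[(1R,6S)-6-(iodomethyl)-2,2-dimethyl-7-oxabicyclo[4.1.0]heptan-1-yl]ethan-1-ol | IC[C@]12CCCC(C)(C)[C@@]1(CCO)O2 | intermediate
35 | (1R)-1-(2-hydroxyethyl)-2,2-dimethyl-6-methylidenecyclohexan-1-ol | OCC[C@]1(O)C(=C)CCCC1(C)C | intermediate
36 | (1R)-1-(2-iodoethyl)-2,2-dimethyl-6-methylidenecyclohexan-1-ol | ICC[C@]1(O)C(=C)CCCC1(C)C | intermediate
37 | triethyl{[(1R)-1-(2-iodoethyl)-2,2-dimethyl-6-methylidenecyclohexyl]oxy}silane | ICC[C@]1(O[Si](CC)(CC)CC)C(=C)CCCC1(C)C | intermediate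
38 | {2-[(1R)-2,2-dimethyl-6-methylidene-1-(triethylsilyloxy)cyclohexyl]ethyl}zinc iodide | I[Zn]CC[C@]1(O[Si](CC)(CC)CC)C(=C)CCCC1(C)C | intermediate
39 | 13-O-triethylsilyl ether of the target | C=C(CCC[C@]1(C)CC[C@@H]([C@@H](C)C(=O)OC)OO1)CC[C@]1(O[Si](CC)(CC)CC)C(=C)CCCC1(C)C | intermediate
40 | CNP0185522.3, 2R,3S,6R,13R | C=C(CCC[C@]1(C)CC[C@@H]([C@@H](C)C(=O)OC)OO1)CC[C@]1(O)C(=C)CCCC1(C)C | target

Total step count: 26.
Longest linear sequence: 14 steps (1, 2, 3, 4, 6, 7, 8, 9, 10, 11, 14, 15, 25, 26).

Steps most likely to fail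

Step 6.
- **What may go wrong:** elimination toward the allylic C2–H, participation of the epoxide oxygen while triflate leaves, or slow substitution at the β-branched secondary carbon.
- **Fallback (sets out from 6, returns at 14):** the labile triflate is replaced by an isolable bromide that is reached through a second inversion. (Z)-But-2-ene is metallated (n-BuLi, KOtBu) to (Z)-crotylpotassium F1. With (+)-Ipc2BOMe and BF3·OEt2 this gives the antipodal (Z)-crotylborane F2. Addition to 6 and perborate work-up should give the syn alcohol F3 (C2 S, C3 S). Appel bromination (CBr4, PPh3, CH2Cl2, 0 °C) inverts C3 and gives the 3R bromide F4, a storable electrophile. Alkylation of 12 with it (CsOH·H2O, DMF, 0 °C to rt) inverts C3 once more and gives 14.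

Step 8.
- **What may go wrong:** partial ionisation at C6 with erosion of the stereochemical transfer, 1,2-hydride shift of the activated epoxide, or competing attack at C7.
- **Fallback (sets out from 10, returns at 16):** the roles of the two carbons are exchanged, so that the O–O unit is first attached to C6 and the ring is closed at C3. Mesylation of 10 (MsCl, Et3N, CH2Cl2, 0 °C) gives the mesylate F5. Perhydrolysis of the epoxide with ethereal H2O2 and catalytic H3PMo12O40 opens it at the tertiary carbon with inversion and gives the β-hydroxy hydroperoxide F6. Cs2CO3 in DMF then deprotonates only the hydroperoxide, which displaces the mesylate in a 6-exo-tet SN2 reaction with inversion at C3. This gives 16 with the same configuration at C3 and C6.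

Step 15.
- **What may go wrong:** competing hydrogen transfer to the bromoalkene, or sluggish reduction of the hindered C7=C8 alkene that forces a large excess of diimide.
- **Fallback (sets out from 20, returns at 39):** C10 is carried through the reduction as a masked ketone, so that C7=C8 is the only alkene present.
  - 2-(2-Bromoethyl)-2-methyl-1,3-dioxolane and PPh3 give the phosphonium bromide F7.
  - NaHMDS gives the ylide F8, which with 20 gives the Z-alkene ketal F9.
  - Diimide as in step 15 gives the saturated ketal F10.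
  - Pyridinium p-toluenesulfonate in wet acetone frees the methyl ketone F11.
  - The methyl group is deprotonated kinetically (KHMDS, one equivalent, THF, −78 °C), which is faster than removal of the hindered tertiary C2–H of the ester. Trapping with N-(5-chloro-2-pyridyl)bis(trifluoromethanesulfonimide) gives the 2-triflyloxy-1-alkene F12.
  - F12 takes the place of 26 in the coupling with 38 and gives 39.

Further compounds
F1 | step 6 | (Z)-crotylpotassium | C/C=C\C[K]
F2 | step 6 | (Z)-crotylbis(isopinocampheyl)borane, Ipc from (−)-α-pinene | C/C=C\CB([C@H]1C[C@H]2C[C@@H]([C@@H]1C)C2(C)C)[C@H]1C[C@H]2C[C@@H]([C@@H]1C)C2(C)C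
F3 | step 6 | (3S,4S)-3-methyl-6-[(2R)-2-methyloxiran-2-yl]hex-1-en-4-ol | C[C@]1(CO1)CC[C@H](O)[C@@H](C)C=C
F4 | step 6 | (2R)-2-[(3R,4S)-3-bromo-4-methylhex-5-en-1-yl]-2-methyloxirane | C[C@]1(CO1)CC[C@@H](Br)[C@@H](C)C=C
F5 | step 8 | (3S,4R)-3-methyl-6-[(2R)-2-methyloxiran-2-yl]hex-1-en-4-yl methanesulfonate | C[C@]1(CO1)CC[C@@H](OS(C)(=O)=O)[C@@H](C)C=C
F6 | step 8 | (3S,4R,7S)-7-hydroperoxy-8-hydroxy-3,7-dimethyloct-1-en-4-yl methanesulfonate | OC[C@@](C)(OO)CC[C@@H](OS(C)(=O)=O)[C@@H](C)C=C
F7 | step 15 | [2-(2-methyl-1,3-dioxolan-2-yl)ethyl]triphenylphosphonium bromide | CC1(CC[P+](c2ccccc2)(c2ccccc2)c2ccccc2)OCCO1.[Br-]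
F8 | step 15 | [2-(2-methyl-1,3-dioxolan-2-yl)ethylidene]triphenylphosphorane | CC1(CC=P(c2ccccc2)(c2ccccc2)c2ccccc2)OCCO1
F9 | step 15 | methyl (2R)-2-{(3S,6S)-6-methyl-6-[(1Z)-3-(2-methyl-1,3-dioxolan-2-yl)prop-1-en-1-yl]-1,2-dioxan-3-yl}propanoate | CC1(C/C=C\[C@]2(C)CC[C@@H]([C@@H](C)C(=O)OC)OO2)OCCO1
F10 | step 15 | methyl (2R)-2-{(3S,6R)-6-methyl-6-[3-(2-methyl-1,3-dioxolan-2-yl)propyl]-1,2-dioxan-3-yl}propanoate | CC1(CCC[C@]2(C)CC[C@@H]([C@@H](C)C(=O)OC)OO2)OCCO1
F11 | step 15 | methyl (2R)-2-[(3S,6R)-6-methyl-6-(4-oxopentyl)-1,2-dioxan-3-yl]propanoate | CC(=O)CCC[C@]1(C)CC[C@@H]([C@@H](C)C(=O)OC)OO1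
F12 | step 15 | methyl (2R)-2-[(3S,6R)-6-methyl-6-{4-[(trifluoromethanesulfonyl)oxy]pent-4-en-1-yl}-1,2-dioxan-3-yl]propanoate | C=C(OS(=O)(=O)C(F)(F)F)CCC[C@]1(C)CC[C@@H]([C@@H](C)C(=O)OC)OO1
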